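## Structural features

Compound 40 is a germacranolide: a cyclodeca-1(10),4-diene (ring carbons C1–C10) trans-fused across C6–C7 to an α-methylene-γ-butyrolactone (O6–C12(=O)–C11(=C13H2)–C7). Both ring alkenes are trisubstituted and ring-cis (C9 cis to C2 across C1=C10, C3 cis to C6 across C4=C5). They are E by the sequence rules only because C14H2OAc on C10 and the C15 aldehyde on C4 outrank the ring carbons. Three stereocentres stand side by side, C6 (R), C7 (R) and C8 (S), with the lactone trans and O6 and O8 syn across C7; O8 carries a 2-(hydroxymethyl)acrylate. The molecule holds three Michael acceptors (methylene lactone, acrylate, enal), an allylic acetate and an aldehyde, and a free O8 can translactonise onto C12, so strong bases, hard nucleophiles and hydride reagents are excluded late in the route. The real difficulty is closing the strained ten-membered ring with control of a trisubstituted alkene geometry; the second is the C8 carbinol, which sits beside a C7 centre whose two ring branches are sterically alike. The key step uses the fact that C5 is bonded to the lactone carbinol carbon C6 and that C4 carries a carbonyl carbon (C15): an aldehyde at C5 of a chiral-pool lactone and a phosphonate-stabilised thioester carbanion at C4 give C4=C5 with C15 trans to C6.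

## Logic of the disconnections

40 is cut at the O8–acyl bond and, formally, at C11=C13 (retro-elimination of an amine), leading through 39 and 37 back to 32 and 35. The acrylate and the methylene lactone are the most reactive acceptors, so they are added and unmasked last. The forward steps must acylate a hindered secondary alcohol without translactonisation and eliminate under very mild base.

32 goes back through 31 to 30 by functional-group changes only: the C15 aldehyde comes from a thioester and O8 from a silyl ether. The thioester is chosen because it can be reduced to the aldehyde in the presence of the lactone and the acetate.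

30 is cut at C4=C5 to give 29. This opens the ten-membered ring and removes one trisubstituted alkene in a single operation. The forward step must close a medium ring at high dilution and place C15 trans to C6.

29 goes back through 28 and 27 to 22 and 25 by cutting C3–C4. The phosphonate carbon is joined to the chain by alkylation, and the C5 aldehyde is released only one step before ring closure. The alkylation must proceed beside a tertiary amine, a lactone and an acetate; a bromide, not an iodide, is used at C3 to limit self-quaternisation.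

22 goes back through 21, 20 and 19 to 18 by cutting the C8–H bond. This leaves a ketone whose reduction must be controlled by the reagent, because C7 offers little intrinsic bias.

18 goes back through 17 and 16 to 9, 11 and 12 by cutting C7–C8 and C11–C13. One tandem operation joins the two halves, sets C7 trans to the C6 substituent taken from the chiral pool, and brings in C13 as a masked methylene group. The demand is clean 1,4-addition of a hindered acyl-anion equivalent and capture of the enolate.

9 is cut at C8–C9 into 7 and 6, a plain alkylation of a dithiane anion with a primary allylic bromide.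

6 goes back through 5 and 4 to 3, and 3 is cut at C1–C10 into 1 and 2. The allylic transposition of 3 fixes the C1=C10 geometry (C9 cis to C2) and differentiates C9 from C14 without protecting-group manoeuvres.

11 comes from 10, 25 from 23 and 24, and 35 from 33 through 34, each by standard functional-group steps.

## Other disconnections considered

Alternative 1: The cut is C5–C6 together with the lactone C–O bond. The open-chain aldehyde ester A1 carries an alkenyl iodide at C5 with iodine cis to C3. Because C15H2OPMB outranks C3, this iodide is E by the sequence rules, and only this isomer maps onto the ring-cis C4=C5 bond. CrCl2 with catalytic NiCl2 would turn the C–I bond into an alkenylchromium species that adds to the C6 aldehyde (Nozaki–Hiyama–Kishi reaction), and the chromium alkoxide should lactonise onto the C12 ester to give A2.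
- In its favour: the reaction is chemoselective for aldehydes and is among the most dependable closures of medium carbocycles. The alkene geometry is fixed before ring closure and carried through with retention, whereas the chosen plan creates it during ring closure; on this point the alternative is the better.
- Against it here: C6 is created in the ring closure under conformational control only. A several-fold excess of divalent chromium is needed. A2 lacks C13, so the methylene group would have to be introduced by enolate chemistry on the macrocycle. C15 must still be deprotected and oxidised, and C14 must be told apart from O8.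
- Comparison: the chosen plan takes C6 from the chiral pool and carries C13 through the ring closure in masked form. Both closures are additions of a carbon nucleophile to an aldehyde, irreversible for chromium and reversible before elimination for the phosphonate. After ring closure the chosen plan needs seven operations and A2 would need about nine; the effort to reach A1 and 29 is roughly equal.

Alternative 2: The cuts are C6–C7 and C8–C9. The silyl enol ether A3 of an eight-membered dienone would add the ketene A4 (from methyl succinyl chloride and Et3N) in a [2+2] cycloaddition. Fluoride would then open the cyclobutanone by retro-aldol cleavage of C6–C9 to the ten-membered 1,3-dione A5.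
- In its favour: both ring-cis alkenes are locked by the eight-membered ring before expansion, which is better than the chosen plan on alkene geometry. C7, C8, C11 and C12 arrive in one operation, and the step count to the ten-membered ring is clearly lower.
- Against it here: A3 is a conjugated cyclooctatrienol ether, prone to 6π electrocyclisation and offering more than one site for cycloaddition. A monoalkylketene such as A4 dimerises readily and is sluggish toward silyl enol ethers. The retro-aldol step can break C6–C7 as well as C6–C9. A5 has only the labile C7 as a stereocentre, so C6, C7 and C8 would all have to be set afterwards on a 1,3-diketone with no handle for absolute configuration, and C13 is still missing.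
- Comparison: the alternative is shorter and safer on alkene geometry. It is weaker on mechanism (three competing pathways in the key step) and much weaker on stereocontrol, which the chosen plan settles with the chiral pool and one reagent-controlled reduction.

Alternative 3: The cut is C7–C8. In the thirteen-membered stannyl ether A6, tin–lithium exchange at C8 (n-BuLi, −78 °C) would trigger a Wittig–Still [2,3] shift. C8 bonds to C7, the O8–C13 bond breaks, and the ring contracts to A7 with an exocyclic C11=C13 bond and a free C8 hydroxyl.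
- In its favour: a thirteen-membered ether should close more easily than a ten-membered carbocycle. C7 and C8 are formed together in one concerted suprafacial step. The methylene group appears without masking and O8 is set free for acylation. On these three points the alternative is the equal or the better of the chosen plan.
- Against it here: a configurationally defined secondary α-alkoxystannane is required (the shift inverts the lithium-bearing carbon), and a [1,2] shift competes. The facial selectivity at C7 relative to C6 inside the large ring is hard to predict. C12 must be oxidised from ether to lactone late, by allylic oxidation with a hexavalent chromium reagent, in the presence of two further allylic positions. C14 and C15 adjustments remain.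
- Comparison: the alternative sets more stereochemistry in the key step but with less predictable control, and it ends with an unselective oxidation. The chosen plan forms no stereocentre in its key step and keeps every oxidation state in place from the start, at the price of a harder ring closure and a longer protecting-group sequence.

Key step: step 18

Assumption: atom labels C1–C15 follow the germacrane numbering of 40. C4 of 27–29 is carried as a mixture of epimers, because step 18 makes it trigonal. Compounds 1, 12, 23 and 33 are taken as purchasable.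

## Route

Step 1
Reactants: 1 3-[(tert-butyldimethylsilyl)oxy]propanal; 2 methyl acrylate
Product: 3 methyl 5-[(tert-butyldimethylsilyl)oxy]-3-hydroxy-2-methylidenepentanoate (racemic)
Conditions: DABCO (1,4-diazabicyclo[2.2.2]octane, 0.5 equiv), neat 2 (3 equiv), rt, 5 d
Reagents that add atoms: none
Why: Morita–Baylis–Hillman reaction; the amine-derived acrylate enolate adds to the unhindered aldehyde and forms the C1–C10 bond. The carbinol centre is destroyed in step 2, so the racemate suffices.

Step 2
Reactants: 3 Morita–Baylis–Hillman adduct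
Product: 4 methyl (2Z)-2-(bromomethyl)-5-[(tert-butyldimethylsilyl)oxy]pent-2-enoate
Conditions: NBS, Me2S, CH2Cl2, 0 °C to rt
Reagents that add atoms: N-bromosuccinimide, O=C1CCC(=O)N1Br
Why: Corey–Kim-type activation of the allylic alcohol and SN2′ delivery of bromide; this transposition should place the ester trans to the alkyl chain, so that the bromomethyl carbon (C9) is cis to C2 as required for C1=C10.

Step 3
Reactants: 4 bromo enoate
Product: 5 (2Z)-2-(bromomethyl)-5-[(tert-butyldimethylsilyl)oxy]pent-2-en-1-ol
Conditions: DIBAL-H (2.2 equiv), CH2Cl2, −78 °C; aq. potassium sodium tartrate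
Reagents that add atoms: none
Why: 1,2-reduction of the enoate by the electrophilic aluminium hydride at low temperature should leave the allylic bromide and the alkene geometry untouched; the new hydroxymethyl carbon is C14.

Step 4
Reactants: 5 bromo allylic alcohol
Product: 6 (3Z)-4-(bromomethyl)-1-[(tert-butyldimethylsilyl)oxy]-5-[(2-methoxypropan-2-yl)oxy]pent-3-ene
Conditions: 2-methoxypropene, pyridinium p-toluenesulfonate (cat.), CH2Cl2, 0 °C
Reagents that add atoms: 2-methoxypropene, C=C(C)OC
Why: acid-catalysed addition of the alcohol to the enol ether gives a mixed acetal that is inert to organolithiums and is cleaved by much milder acid than the trityl and silyl ethers used later.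

Step 5
Reactants: 7 1,3-dithiane; 6 acetal-protected allylic bromide
Product: 9 2-[(2E)-5-[(tert-butyldimethylsilyl)oxy]-2-{[(2-methoxypropan-2-yl)oxy]methyl}pent-2-en-1-yl]-1,3-dithiane, via 2-lithio-1,3-dithiane 8 (not isolated)
Conditions: n-BuLi, THF, −30 °C; then 6, −78 °C to −20 °C
Reagents that add atoms: none
Why: alkylation of the sulfur-stabilised carbanion at the primary allylic bromide (SN2 at C9, not SN2′ at the more hindered C1) forms C8–C9 and keeps the alkene geometry.

Step 6
Reactants: 10 (5S)-5-(hydroxymethyl)furan-2(5H)-one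
Product: 11 (5S)-5-[(trityloxy)methyl]furan-2(5H)-one
Conditions: TrCl, pyridine, 4-(dimethylamino)pyridine (cat.), CH2Cl2, rt
Reagents that add atoms: trityl chloride, ClC(c1ccccc1)(c1ccccc1)c1ccccc1
Why: selective etherification of the primary alcohol; the bulky trityl group shields one face of the butenolide in step 7.

Step 7
Reactants: 9 allyl dithiane; 11 trityl butenolide; 12 N,N-dimethylmethyleneiminium iodide
Product: 16 (3R,4S,5S)-4-{2-[(2E)-5-[(tert-butyldimethylsilyl)oxy]-2-(hydroxymethyl)pent-2-en-1-yl]-1,3-dithian-2-yl}-3-[(dimethylamino)methyl]-5-[(trityloxy)methyl]oxolan-2-one, via lithiated dithiane 13 (not isolated), via lithium enolate 14 (not isolated), via acetal-protected Mannich base 15 (not isolated)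
Conditions: n-BuLi, THF, −30 °C; 11, THF/DMPU, −78 °C; 12, −78 °C to rt; then pyridinium p-toluenesulfonate (1.3 equiv), MeOH, 0 °C
Reagents that add atoms: none
Why: tandem Michael addition–Mannich trapping; the lithiated 2-alkyl-1,3-dithiane adds 1,4 to the butenolide anti to the trityloxymethyl group (sets C7), and the enolate is aminomethylated anti to the new C7 substituent (sets C11, later made trigonal). Mild acid methanolysis then removes only the mixed acetal and frees O14.

Step 8
Reactants: 16 dithiane lactone with free C14 hydroxyl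
Product: 17 (3R,4S,5S)-4-{2-[(2E)-2-[(acetyloxy)methyl]-5-[(tert-butyldimethylsilyl)oxy]pent-2-en-1-yl]-1,3-dithian-2-yl}-3-[(dimethylamino)methyl]-5-[(trityloxy)methyl]oxolan-2-one
Conditions: Ac2O, pyridine, 4-(dimethylamino)pyridine (cat.), CH2Cl2, 0 °C
Reagents that add atoms: acetic anhydride, CC(=O)OC(C)=O
Why: acylation of the only free hydroxyl group installs the C14 acetate of the target before any base-sensitive ketone is present.

Step 9
Reactants: 17 dithiane acetate
Product: 18 (3R,4S,5S)-4-[(3E)-3-[(acetyloxy)methyl]-6-[(tert-butyldimethylsilyl)oxy]hex-3-enoyl]-3-[(dimethylamino)methyl]-5-[(trityloxy)methyl]oxolan-2-one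
Conditions: Hg(ClO4)2, CaCO3, THF/H2O (5:1), 0 °C
Reagents that add atoms: water, O
Why: thiophilic divalent mercury activates the dithioacetal for hydrolysis while CaCO3 buffers the acid, so trityl ether, silyl ether and acetate should survive; the β-acyloxy ketone is used at once to avoid retro-Michael opening of the lactone.

Step 10
Reactants: 18 C8 ketone
Product: 19 (3R,4R,5S)-4-[(1S,3E)-3-[(acetyloxy)methyl]-6-[(tert-butyldimethylsilyl)oxy]-1-hydroxyhex-3-en-1-yl]-3-[(dimethylamino)methyl]-5-[(trityloxy)methyl]oxolan-2-one
Conditions: (R)-1-methyl-3,3-diphenyltetrahydro-1H,3H-pyrrolo[1,2-c][1,3,2]oxazaborole (0.5 equiv), catecholborane, toluene, −78 °C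
Reagents that add atoms: none
Why: Corey–Bakshi–Shibata reduction; the catalyst distinguishes the branched C7 side from the C9 methylene side, and the (R)-catalyst should deliver hydride to the face that gives (8S). Reagent control is chosen because the two ring branches at C7 are too alike for reliable Felkin–Anh control, and catecholborane avoids a stable amine–borane adduct.

Step 11
Reactants: 19 C8 alcohol
Product: 20 (3R,4S,5S)-4-[(1S,3E)-3-[(acetyloxy)methyl]-1,6-bis[(tert-butyldimethylsilyl)oxy]hex-3-en-1-yl]-3-[(dimethylamino)methyl]-5-[(trityloxy)methyl]oxolan-2-one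
Conditions: TBSOTf, 2,6-lutidine, CH2Cl2, −78 °C to 0 °C
Reagents that add atoms: tert-butyldimethylsilyl triflate, CC(C)(C)[Si](C)(C)OS(=O)(=O)C(F)(F)F
Why: the silyl triflate silylates the hindered secondary alcohol; protecting O8 at once removes the risk of translactonisation onto C12.

Step 12
Reactants: 20 bis-silyl ether
Product: 21 (3R,4S,5S)-4-[(1S,3E)-3-[(acetyloxy)methyl]-1-[(tert-butyldimethylsilyl)oxy]-6-hydroxyhex-3-en-1-yl]-3-[(dimethylamino)methyl]-5-[(trityloxy)methyl]oxolan-2-one
Conditions: HF·pyridine, pyridine, THF, 0 °C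
Reagents that add atoms: none
Why: rate-selective cleavage of the primary silyl ether; the secondary ether next to the C7 branch and the trityl ether should survive the buffered fluoride.

Step 13
Reactants: 21 C3 alcohol
Product: 22 (3R,4S,5S)-4-[(1S,3E)-3-[(acetyloxy)methyl]-6-bromo-1-[(tert-butyldimethylsilyl)oxy]hex-3-en-1-yl]-3-[(dimethylamino)methyl]-5-[(trityloxy)methyl]oxolan-2-one
Conditions: CBr4, PPh3, CH2Cl2, 0 °C
Reagents that add atoms: tetrabromomethane, BrC(Br)(Br)Br
Why: Appel bromination under neutral conditions; the bromide is preferred to the iodide because it alkylates the tertiary amine of a second molecule much more slowly.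

Step 14
Reactants: 23 (diethoxyphosphoryl)acetic acid; 24 ethanethiol
Product: 25 S-ethyl 2-(diethoxyphosphoryl)ethanethioate
Conditions: DCC, 4-(dimethylamino)pyridine (cat.), CH2Cl2, 0 °C to rt
Reagents that add atoms: none
Why: Steglich-type thioesterification of the carboxylic acid by the thiol through the carbodiimide-activated acid.

Step 15
Reactants: 25 phosphono thioacetate; 22 C3 bromide
Product: 27 S-ethyl (5E,8S)-6-[(acetyloxy)methyl]-8-[(tert-butyldimethylsilyl)oxy]-2-(diethoxyphosphoryl)-8-{(2S,3S,4R)-4-[(dimethylamino)methyl]-5-oxo-2-[(trityloxy)methyl]oxolan-3-yl}oct-5-enethioate (C2 epimers), via sodium phosphonate salt 26 (not isolated)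
Conditions: NaH, 25 (3 equiv), DMF, 0 °C; then 22 (added slowly), NaI (cat.), 45 °C
Reagents that add atoms: none
Why: C-alkylation of a phosphonate-stabilised carbanion by a primary bromide forms C3–C4; the excess of the soft anion suppresses dialkylation and outcompetes the amine for the halide, and it is too weakly basic to attack lactone or acetate.

Step 16
Reactants: 27 trityl ether
Product: 28 S-ethyl (5E,8S)-6-[(acetyloxy)methyl]-8-[(tert-butyldimethylsilyl)oxy]-2-(diethoxyphosphoryl)-8-[(2S,3S,4R)-4-[(dimethylamino)methyl]-2-(hydroxymethyl)-5-oxooxolan-3-yl]oct-5-enethioate (C2 epimers)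
Conditions: (+)-camphor-10-sulfonic acid (1.3 equiv), MeOH/CH2Cl2 (1:1), 0 °C
Reagents that add atoms: none
Why: acid-catalysed solvolysis of the trityl ether through the stabilised trityl cation; one equivalent of acid is taken up by the amine, and the hindered secondary silyl ether should be stable under these conditions.

Step 17
Reactants: 28 C5 alcohol
Product: 29 S-ethyl (5E,8S)-6-[(acetyloxy)methyl]-8-[(tert-butyldimethylsilyl)oxy]-2-(diethoxyphosphoryl)-8-{(2S,3S,4R)-4-[(dimethylamino)methyl]-2-formyl-5-oxooxolan-3-yl}oct-5-enethioate (C2 epimers)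
Conditions: Dess–Martin periodinane, NaHCO3, CH2Cl2, 0 °C to rt
Reagents that add atoms: none
Why: buffered, non-basic oxidation of the primary alcohol to the α-acyloxy aldehyde without epimerising C6 or touching the acidic phosphonate; the crude aldehyde is used directly.

Step 18
Reactants: 29 lactone aldehyde with phosphono thioester
Product: 30 S-ethyl (3R,3aS,4S,6E,10E,11aR)-6-[(acetyloxy)methyl]-4-[(tert-butyldimethylsilyl)oxy]-3-[(dimethylamino)methyl]-2-oxo-2,3,3a,4,5,8,9,11a-octahydrocyclodeca[b]furan-10-carbothioate
Conditions: LiCl (10 equiv), DBU (3 equiv), MeCN, slow addition of 29 to 1 mM, rt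
Reagents that add atoms: none
Why: LiCl and DBU (Masamune–Roush conditions) generate the lithium-chelated phosphonate carbanion at C4 without a strong base; it adds to the C5 aldehyde in a 10-exo-trig attack that closes the only new ring, the ten-membered carbocycle, and syn-elimination of lithium diethyl phosphate from the oxaphosphetane gives C4=C5. The closest known reaction type is the intramolecular Horner–Wadsworth–Emmons macrocyclisation of ω-formyl phosphonoacetates under LiCl/amine conditions. No stereocentre is created: both C4 epimers of 29 converge because C4 becomes trigonal, and C6, C7, C8 and C11 are spectators. The selectivity needed is geometric, C15 trans to C6 (C3 cis to C6); this is the intrinsic preference of a carbonyl-stabilised phosphonate, since addition is reversible and the adduct leading to this isomer eliminates faster. The ring should reinforce it, because the other isomer would put a ring-trans trisubstituted alkene into a ten-membered ring that already holds a ring-cis alkene and a trans-fused lactone. Chemoselectivity rests on the substrate: the methylene lactone is masked as its dimethylamine adduct, O8 is silylated so it cannot attack C12, and the hindered amidine does not attack the thioester. Dimerisation is the competing pathway and is countered by slow addition to millimolar concentration, helped by the ring-cis C1=C10 alkene and the lactone, which shorten the C4–C5 distance. C6 is α to the aldehyde, but the trans-disubstituted lactone is the thermodynamically preferred arrangement and the aldehyde is consumed as it meets the base.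

Step 19
Reactants: 30 macrocyclic thioester
Product: 31 [(3R,3aS,4S,6E,10E,11aR)-4-[(tert-butyldimethylsilyl)oxy]-3-[(dimethylamino)methyl]-10-formyl-2-oxo-2,3,3a,4,5,8,9,11a-octahydrocyclodeca[b]furan-6-yl]methyl acetate
Conditions: Et3SiH, Pd/C (10%), acetone, rt
Reagents that add atoms: none
Why: Fukuyama reduction; zerovalent palladium inserts into the C–S bond and the acylpalladium species is reduced by the silane to the aldehyde, which leaves lactone and acetate untouched. A lead-poisoned Pd/CaCO3 catalyst can be substituted if the alkenes or the allylic acetate react.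

Step 20
Reactants: 31 silyl-protected enal
Product: 32 [(3R,3aR,4S,6E,10E,11aR)-3-[(dimethylamino)methyl]-10-formyl-4-hydroxy-2-oxo-2,3,3a,4,5,8,9,11a-octahydrocyclodeca[b]furan-6-yl]methyl acetate
Conditions: HF·pyridine, THF, 0 °C to rt
Reagents that add atoms: none
Why: fluoride cleavage of the secondary silyl ether under acidic conditions, where the amine is protonated and base-induced translactonisation or acetate migration should not occur.

Step 21
Reactants: 33 ethyl 2-(hydroxymethyl)prop-2-enoate
Product: 34 ethyl 2-{[(tert-butyldimethylsilyl)oxy]methyl}prop-2-enoate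
Conditions: TBSCl, imidazole, CH2Cl2, 0 °C to rt
Reagents that add atoms: tert-butyldimethylsilyl chloride, CC(C)(C)[Si](C)(C)Cl
Why: standard silylation of a primary allylic alcohol through the N-silylimidazolium species.

Step 22
Reactants: 34 silyl-protected ester
Product: 35 2-{[(tert-butyldimethylsilyl)oxy]methyl}prop-2-enoic acid
Conditions: LiOH, THF/H2O, 0 °C to rt; then 0.5 M HCl to pH 4
Reagents that add atoms: lithium hydroxide, [Li+].[OH-]
Why: saponification of the ethyl ester; the primary silyl ether is stable to aqueous hydroxide at this temperature and to the brief mild acidification.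

Step 23
Reactants: 35 silyl-protected acrylic acid; 32 C8 alcohol
Product: 37 (3R,3aR,4S,6E,10E,11aR)-6-[(acetyloxy)methyl]-3-[(dimethylamino)methyl]-10-formyl-2-oxo-2,3,3a,4,5,8,9,11a-octahydrocyclodeca[b]furan-4-yl 2-{[(tert-butyldimethylsilyl)oxy]methyl}prop-2-enoate, via mixed anhydride 36 (not isolated)
Conditions: 2,4,6-trichlorobenzoyl chloride, Et3N, toluene, rt; then 32, 4-(dimethylamino)pyridine, toluene, rt
Reagents that add atoms: none
Why: Yamaguchi esterification; the acylpyridinium species formed from the mixed anhydride acylates the hindered secondary alcohol with retention at C8, and the methylene lactone stays masked so that O8 cannot add to C13.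

Step 24
Reactants: 37 C8 ester with masked lactone
Product: 39 (3aR,4S,6E,10E,11aR)-6-[(acetyloxy)methyl]-10-formyl-3-methylidene-2-oxo-2,3,3a,4,5,8,9,11a-octahydrocyclodeca[b]furan-4-yl 2-{[(tert-butyldimethylsilyl)oxy]methyl}prop-2-enoate, via trimethylammonium iodide 38 (not isolated)
Conditions: MeI, MeCN, rt; then aq. NaHCO3, EtOAc, rt
Reagents that add atoms: none
Why: quaternisation of the only basic nitrogen, then E1cB elimination of trimethylamine from the β-ammonio lactone under bicarbonate, which is too mild to affect the enal, the esters or the acrylate.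

Step 25
Reactants: 39 silyl-protected target
Product: 40 (3aR,4S,6E,10E,11aR)-6-[(acetyloxy)methyl]-10-formyl-3-methylidene-2-oxo-2,3,3a,4,5,8,9,11a-octahydrocyclodeca[b]furan-4-yl 2-(hydroxymethyl)prop-2-enoate
Conditions: HF·pyridine, pyridine, THF, 0 °C
Reagents that add atoms: none
Why: buffered fluoride cleavage of the primary allylic silyl ether; no base or nucleophile strong enough to add to the three acceptors is present.

## Compound list

1 | 3-[(tert-butyldimethylsilyl)oxy]propanal | O=CCCO[Si](C)(C)C(C)(C)C | starting material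
2 | methyl acrylate | C=CC(=O)OC | starting material
3 | methyl 5-[(tert-butyldimethylsilyl)oxy]-3-hydroxy-2-methylidenepentanoate (racemic) | C=C(C(=O)OC)C(O)CCO[Si](C)(C)C(C)(C)C | intermediate
4 | methyl (2Z)-2-(bromomethyl)-5-[(tert-butyldimethylsilyl)oxy]pent-2-enoate | BrC/C(C(=O)OC)=C\CCO[Si](C)(C)C(C)(C)C | intermediate
5 | (2Z)-2-(bromomethyl)-5-[(tert-butyldimethylsilyl)oxy]pent-2-en-1-ol | BrC/C(CO)=C\CCO[Si](C)(C)C(C)(C)C | intermediate
6 | (3Z)-4-(bromomethyl)-1-[(tert-butyldimethylsilyl)oxy]-5-[(2-methoxypropan-2-yl)oxy]pent-3-ene | BrC/C(COC(C)(C)OC)=C\CCO[Si](C)(C)C(C)(C)C | intermediate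
7 | 1,3-dithiane | C1CSCSC1 | starting material
8 | 2-lithio-1,3-dithiane | [Li]C1SCCCS1 | intermediate
9 | 2-[(2E)-5-[(tert-butyldimethylsilyl)oxy]-2-{[(2-methoxypropan-2-yl)oxy]methyl}pent-2-en-1-yl]-1,3-dithiane | C(C1SCCCS1)/C(COC(C)(C)OC)=C\CCO[Si](C)(C)C(C)(C)C | intermediate
10 | (5S)-5-(hydroxymethyl)furan-2(5H)-one | O=C1C=C[C@@H](CO)O1 | starting material
11 | (5S)-5-[(trityloxy)methyl]furan-2(5H)-one | O=C1C=C[C@@H](COC(c2ccccc2)(c2ccccc2)c2ccccc2)O1 | intermediate
12 | N,N-dimethylmethyleneiminium iodide | C=[N+](C)C.[I-] | starting material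
13 | 2-lithio derivative of 9 | [Li]C1(SCCCS1)C/C(COC(C)(C)OC)=C\CCO[Si](C)(C)C(C)(C)C | intermediate
14 | lithium (4S,5S)-4-{2-[(2E)-5-[(tert-butyldimethylsilyl)oxy]-2-{[(2-methoxypropan-2-yl)oxy]methyl}pent-2-en-1-yl]-1,3-dithian-2-yl}-5-[(trityloxy)methyl]-4,5-dihydrofuran-2-olate | C(c1ccccc1)(c1ccccc1)(c1ccccc1)OC[C@H]2OC(O[Li])=C[C@@H]2C3(SCCCS3)C/C(COC(C)(C)OC)=C\CCO[Si](C)(C)C(C)(C)C | intermediate
15 | (3R,4S,5S)-4-{2-[(2E)-5-[(tert-butyldimethylsilyl)oxy]-2-{[(2-methoxypropan-2-yl)oxy]methyl}pent-2-en-1-yl]-1,3-dithian-2-yl}-3-[(dimethylamino)methyl]-5-[(trityloxy)methyl]oxolan-2-one | C(c1ccccc1)(c1ccccc1)(c1ccccc1)OC[C@H]2OC(=O)[C@@H](CN(C)C)[C@@H]2C3(SCCCS3)C/C(COC(C)(C)OC)=C\CCO[Si](C)(C)C(C)(C)C | intermediate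
16 | (3R,4S,5S)-4-{2-[(2E)-5-[(tert-butyldimethylsilyl)oxy]-2-(hydroxymethyl)pent-2-en-1-yl]-1,3-dithian-2-yl}-3-[(dimethylamino)methyl]-5-[(trityloxy)methyl]oxolan-2-one | C(c1ccccc1)(c1ccccc1)(c1ccccc1)OC[C@H]2OC(=O)[C@@H](CN(C)C)[C@@H]2C3(SCCCS3)C/C(CO)=C\CCO[Si](C)(C)C(C)(C)C | intermediate
17 | (3R,4S,5S)-4-{2-[(2E)-2-[(acetyloxy)methyl]-5-[(tert-butyldimethylsilyl)oxy]pent-2-en-1-yl]-1,3-dithian-2-yl}-3-[(dimethylamino)methyl]-5-[(trityloxy)methyl]oxolan-2-one | C(c1ccccc1)(c1ccccc1)(c1ccccc1)OC[C@H]2OC(=O)[C@@H](CN(C)C)[C@@H]2C3(SCCCS3)C/C(COC(C)=O)=C\CCO[Si](C)(C)C(C)(C)C | intermediate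
18 | (3R,4S,5S)-4-[(3E)-3-[(acetyloxy)methyl]-6-[(tert-butyldimethylsilyl)oxy]hex-3-enoyl]-3-[(dimethylamino)methyl]-5-[(trityloxy)methyl]oxolan-2-one | C(c1ccccc1)(c1ccccc1)(c1ccccc1)OC[C@H]2OC(=O)[C@@H](CN(C)C)[C@@H]2C(=O)C/C(COC(C)=O)=C\CCO[Si](C)(C)C(C)(C)C | intermediate
19 | (3R,4R,5S)-4-[(1S,3E)-3-[(acetyloxy)methyl]-6-[(tert-butyldimethylsilyl)oxy]-1-hydroxyhex-3-en-1-yl]-3-[(dimethylamino)methyl]-5-[(trityloxy)methyl]oxolan-2-one | C(c1ccccc1)(c1ccccc1)(c1ccccc1)OC[C@H]2OC(=O)[C@@H](CN(C)C)[C@@H]2[C@@H](O)C/C(COC(C)=O)=C\CCO[Si](C)(C)C(C)(C)C | intermediate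
20 | (3R,4S,5S)-4-[(1S,3E)-3-[(acetyloxy)methyl]-1,6-bis[(tert-butyldimethylsilyl)oxy]hex-3-en-1-yl]-3-[(dimethylamino)methyl]-5-[(trityloxy)methyl]oxolan-2-one | C(c1ccccc1)(c1ccccc1)(c1ccccc1)OC[C@H]2OC(=O)[C@@H](CN(C)C)[C@@H]2[C@@H](O[Si](C)(C)C(C)(C)C)C/C(COC(C)=O)=C\CCO[Si](C)(C)C(C)(C)C | intermediate
21 | (3R,4S,5S)-4-[(1S,3E)-3-[(acetyloxy)methyl]-1-[(tert-butyldimethylsilyl)oxy]-6-hydroxyhex-3-en-1-yl]-3-[(dimethylamino)methyl]-5-[(trityloxy)methyl]oxolan-2-one | C(c1ccccc1)(c1ccccc1)(c1ccccc1)OC[C@H]2OC(=O)[C@@H](CN(C)C)[C@@H]2[C@@H](O[Si](C)(C)C(C)(C)C)C/C(COC(C)=O)=C\CCO | intermediate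
22 | (3R,4S,5S)-4-[(1S,3E)-3-[(acetyloxy)methyl]-6-bromo-1-[(tert-butyldimethylsilyl)oxy]hex-3-en-1-yl]-3-[(dimethylamino)methyl]-5-[(trityloxy)methyl]oxolan-2-one | C(c1ccccc1)(c1ccccc1)(c1ccccc1)OC[C@H]2OC(=O)[C@@H](CN(C)C)[C@@H]2[C@@H](O[Si](C)(C)C(C)(C)C)C/C(COC(C)=O)=C\CCBr | intermediate
23 | (diethoxyphosphoryl)acetic acid | OC(=O)CP(=O)(OCC)OCC | starting material
24 | ethanethiol | CCS | starting material
25 | S-ethyl 2-(diethoxyphosphoryl)ethanethioate | CCSC(=O)CP(=O)(OCC)OCC | intermediate
26 | sodium salt of 25 (C2 carbanion) | [Na+].CCSC(=O)[CH-]P(=O)(OCC)OCC | intermediate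
27 | S-ethyl (5E,8S)-6-[(acetyloxy)methyl]-8-[(tert-butyldimethylsilyl)oxy]-2-(diethoxyphosphoryl)-8-{(2S,3S,4R)-4-[(dimethylamino)methyl]-5-oxo-2-[(trityloxy)methyl]oxolan-3-yl}oct-5-enethioate (C2 epimers) | C(c1ccccc1)(c1ccccc1)(c1ccccc1)OC[C@H]2OC(=O)[C@@H](CN(C)C)[C@@H]2[C@@H](O[Si](C)(C)C(C)(C)C)C/C(COC(C)=O)=C\CCC(C(=O)SCC)P(=O)(OCC)OCC | intermediate
28 | S-ethyl (5E,8S)-6-[(acetyloxy)methyl]-8-[(tert-butyldimethylsilyl)oxy]-2-(diethoxyphosphoryl)-8-[(2S,3S,4R)-4-[(dimethylamino)methyl]-2-(hydroxymethyl)-5-oxooxolan-3-yl]oct-5-enethioate (C2 epimers) | OC[C@H]2OC(=O)[C@@H](CN(C)C)[C@@H]2[C@@H](O[Si](C)(C)C(C)(C)C)C/C(COC(C)=O)=C\CCC(C(=O)SCC)P(=O)(OCC)OCC | intermediate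
29 | S-ethyl (5E,8S)-6-[(acetyloxy)methyl]-8-[(tert-butyldimethylsilyl)oxy]-2-(diethoxyphosphoryl)-8-{(2S,3S,4R)-4-[(dimethylamino)methyl]-2-formyl-5-oxooxolan-3-yl}oct-5-enethioate (C2 epimers) | O=C[C@H]2OC(=O)[C@@H](CN(C)C)[C@@H]2[C@@H](O[Si](C)(C)C(C)(C)C)C/C(COC(C)=O)=C\CCC(C(=O)SCC)P(=O)(OCC)OCC | intermediate
30 | S-ethyl (3R,3aS,4S,6E,10E,11aR)-6-[(acetyloxy)methyl]-4-[(tert-butyldimethylsilyl)oxy]-3-[(dimethylamino)methyl]-2-oxo-2,3,3a,4,5,8,9,11a-octahydrocyclodeca[b]furan-10-carbothioate | CC(C)(C)[Si](C)(C)O[C@H]1C/C(COC(C)=O)=C\CC/C(C(=O)SCC)=C\[C@H]2OC(=O)[C@@H](CN(C)C)[C@H]12 | intermediate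
31 | [(3R,3aS,4S,6E,10E,11aR)-4-[(tert-butyldimethylsilyl)oxy]-3-[(dimethylamino)methyl]-10-formyl-2-oxo-2,3,3a,4,5,8,9,11a-octahydrocyclodeca[b]furan-6-yl]methyl acetate | CC(C)(C)[Si](C)(C)O[C@H]1C/C(COC(C)=O)=C\CC/C(C=O)=C\[C@H]2OC(=O)[C@@H](CN(C)C)[C@H]12 | intermediate
32 | [(3R,3aR,4S,6E,10E,11aR)-3-[(dimethylamino)methyl]-10-formyl-4-hydroxy-2-oxo-2,3,3a,4,5,8,9,11a-octahydrocyclodeca[b]furan-6-yl]methyl acetate | O[C@H]1C/C(COC(C)=O)=C\CC/C(C=O)=C\[C@H]2OC(=O)[C@@H](CN(C)C)[C@H]12 | intermediate
33 | ethyl 2-(hydroxymethyl)prop-2-enoate | C=C(CO)C(=O)OCC | starting material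
34 | ethyl 2-{[(tert-butyldimethylsilyl)oxy]methyl}prop-2-enoate | C=C(CO[Si](C)(C)C(C)(C)C)C(=O)OCC | intermediate
35 | 2-{[(tert-butyldimethylsilyl)oxy]methyl}prop-2-enoic acid | C=C(CO[Si](C)(C)C(C)(C)C)C(=O)O | intermediate
36 | 2-{[(tert-butyldimethylsilyl)oxy]methyl}prop-2-enoic 2,4,6-trichlorobenzoic anhydride | C=C(CO[Si](C)(C)C(C)(C)C)C(=O)OC(=O)c1c(Cl)cc(Cl)cc1Cl | intermediate
37 | (3R,3aR,4S,6E,10E,11aR)-6-[(acetyloxy)methyl]-3-[(dimethylamino)methyl]-10-formyl-2-oxo-2,3,3a,4,5,8,9,11a-octahydrocyclodeca[b]furan-4-yl 2-{[(tert-butyldimethylsilyl)oxy]methyl}prop-2-enoate | C=C(CO[Si](C)(C)C(C)(C)C)C(=O)O[C@H]1C/C(COC(C)=O)=C\CC/C(C=O)=C\[C@H]2OC(=O)[C@@H](CN(C)C)[C@H]12 | intermediate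
38 | N,N,N-trimethylammonium iodide of 37 (quaternised at the C13 nitrogen) | C=C(CO[Si](C)(C)C(C)(C)C)C(=O)O[C@H]1C/C(COC(C)=O)=C\CC/C(C=O)=C\[C@H]2OC(=O)[C@@H](C[N+](C)(C)C)[C@H]12.[I-] | intermediate
39 | (3aR,4S,6E,10E,11aR)-6-[(acetyloxy)methyl]-10-formyl-3-methylidene-2-oxo-2,3,3a,4,5,8,9,11a-octahydrocyclodeca[b]furan-4-yl 2-{[(tert-butyldimethylsilyl)oxy]methyl}prop-2-enoate | C=C(CO[Si](C)(C)C(C)(C)C)C(=O)O[C@H]1C/C(COC(C)=O)=C\CC/C(C=O)=C\[C@H]2OC(=O)C(=C)[C@H]12 | intermediate
40 | (3aR,4S,6E,10E,11aR)-6-[(acetyloxy)methyl]-10-formyl-3-methylidene-2-oxo-2,3,3a,4,5,8,9,11a-octahydrocyclodeca[b]furan-4-yl 2-(hydroxymethyl)prop-2-enoate | C=C(CO)C(=O)O[C@H]1C/C(COC(C)=O)=C\CC/C(C=O)=C\[C@H]2OC(=O)C(=C)[C@H]12 | target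

## Step count and least certain steps

Total: 25 steps. Longest linear sequence: 21 steps (steps 1–5, 7–13, 15–20, 23–25, from 1 to 40).

Step 18 (key step). The most likely failure is intermolecular olefination to cyclic dimers and oligomers, because the ten-membered transition state carries transannular strain. Slow base-induced epimerisation at C6 of the unreacted aldehyde may accompany it. The fallback sets out from 22 and returns at 30; it replaces the olefination by a reversible aldol-type closure that becomes irreversible only on decarboxylation. Mono-tert-butyl malonate is converted with ethanethiol and DCC into tert-butyl S-ethyl thiomalonate F1. Its sodium salt is alkylated by 22 to give the thiomalonate F2. Dilute TFA with Et3SiH in CH2Cl2 cleaves the tert-butyl ester and the trityl ether together to the malonic acid half thioester alcohol F3. Dess–Martin oxidation gives the aldehyde acid F4. Piperidine in pyridine/toluene at high dilution should then close the ring by decarboxylative Knoevenagel condensation and give 30 directly.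

Step 7. The most likely failure is incomplete capture of the hindered lithium enolate by the sparingly soluble iminium salt, with proton transfer giving the unfunctionalised lactone. Deprotonation of 11 at its γ-position by the strongly basic dithianyl anion is a second loss channel. The fallback sets out from 9 and 11 and returns at 15; it separates the two bond formations. The conjugate addition is quenched with NH4Cl to give the protonated adduct F5. F5 is then deprotonated at C11 with LDA at −78 °C and the homogeneous enolate solution is treated with 12, which gives 15 and, after the acid methanolysis, 16.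

Step 10. The most likely failure is poor facial selectivity, if the intrinsic bias of the C7 centre opposes the catalyst or if the tertiary amine binds boron and opens an uncatalysed pathway. The fallback sets out from 18 and returns at 19; it corrects the configuration after the reduction. 18 is reduced with NaBH4/CeCl3 in MeOH at −78 °C and the epimers are separated. The (8R) alcohol F6 is inverted by a Mitsunobu reaction with chloroacetic acid (PPh3, DIAD) to the (8S) chloroacetate F7. Thiourea and NaHCO3 in EtOH remove the chloroacetyl group in the presence of the C14 acetate and give 19.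

Step 15. The most likely failures are alkylation of the amine nitrogen of one molecule by the bromide of another, loss of HBr from the homoallylic bromide to a conjugated diene, and dialkylation of the phosphonate. The fallback sets out from 21 and returns at 27; it avoids any alkyl halide. Alcohol 21 and 25 are heated with cyanomethylenetributylphosphorane in toluene (100 °C), a Mitsunobu-type dehydrative C-alkylation of an acidic C–H compound, which gives 27 directly and skips step 13.

Step 19. The most likely failures are hydrogenolysis of the allylic acetate or saturation or migration of the conjugated alkene on the palladium surface, and slowing of the catalyst by the amine. The fallback sets out from 30 and returns at 31; it replaces the catalytic reduction by a hydride reduction and reoxidation. NaBH4 with CeCl3 in EtOH/THF at −20 °C should reduce the thioester, which is more reactive than the lactone and the acetate, to the allylic alcohol F8. MnO2 in CH2Cl2 then oxidises F8 to 31.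

## Further compounds

F1 | step 18 | tert-butyl S-ethyl thiomalonate (tert-butyl 3-(ethylsulfanyl)-3-oxopropanoate) | CCSC(=O)CC(=O)OC(C)(C)C
F2 | step 18 | tert-butyl (5E,8S)-6-[(acetyloxy)methyl]-8-[(tert-butyldimethylsilyl)oxy]-8-{(2S,3S,4R)-4-[(dimethylamino)methyl]-5-oxo-2-[(trityloxy)methyl]oxolan-3-yl}-2-[(ethylsulfanyl)carbonyl]oct-5-enoate (C2 epimers) | C(c1ccccc1)(c1ccccc1)(c1ccccc1)OC[C@H]2OC(=O)[C@@H](CN(C)C)[C@@H]2[C@@H](O[Si](C)(C)C(C)(C)C)C/C(COC(C)=O)=C\CCC(C(=O)SCC)C(=O)OC(C)(C)C
F3 | step 18 | (5E,8S)-6-[(acetyloxy)methyl]-8-[(tert-butyldimethylsilyl)oxy]-8-[(2S,3S,4R)-4-[(dimethylamino)methyl]-2-(hydroxymethyl)-5-oxooxolan-3-yl]-2-[(ethylsulfanyl)carbonyl]oct-5-enoic acid (C2 epimers) | OC[C@H]2OC(=O)[C@@H](CN(C)C)[C@@H]2[C@@H](O[Si](C)(C)C(C)(C)C)C/C(COC(C)=O)=C\CCC(C(=O)SCC)C(=O)O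
F4 | step 18 | (5E,8S)-6-[(acetyloxy)methyl]-8-[(tert-butyldimethylsilyl)oxy]-8-{(2S,3S,4R)-4-[(dimethylamino)methyl]-2-formyl-5-oxooxolan-3-yl}-2-[(ethylsulfanyl)carbonyl]oct-5-enoic acid (C2 epimers) | O=C[C@H]2OC(=O)[C@@H](CN(C)C)[C@@H]2[C@@H](O[Si](C)(C)C(C)(C)C)C/C(COC(C)=O)=C\CCC(C(=O)SCC)C(=O)O
F5 | step 7 | (4S,5S)-4-{2-[(2E)-5-[(tert-butyldimethylsilyl)oxy]-2-{[(2-methoxypropan-2-yl)oxy]methyl}pent-2-en-1-yl]-1,3-dithian-2-yl}-5-[(trityloxy)methyl]oxolan-2-one | C(c1ccccc1)(c1ccccc1)(c1ccccc1)OC[C@H]2OC(=O)C[C@@H]2C3(SCCCS3)C/C(COC(C)(C)OC)=C\CCO[Si](C)(C)C(C)(C)C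
F6 | step 10 | (3R,4R,5S)-4-[(1R,3E)-3-[(acetyloxy)methyl]-6-[(tert-butyldimethylsilyl)oxy]-1-hydroxyhex-3-en-1-yl]-3-[(dimethylamino)methyl]-5-[(trityloxy)methyl]oxolan-2-one | C(c1ccccc1)(c1ccccc1)(c1ccccc1)OC[C@H]2OC(=O)[C@@H](CN(C)C)[C@@H]2[C@H](O)C/C(COC(C)=O)=C\CCO[Si](C)(C)C(C)(C)C
F7 | step 10 | (1S,3E)-3-[(acetyloxy)methyl]-6-[(tert-butyldimethylsilyl)oxy]-1-{(2S,3R,4R)-4-[(dimethylamino)methyl]-5-oxo-2-[(trityloxy)methyl]oxolan-3-yl}hex-3-en-1-yl chloroacetate | C(c1ccccc1)(c1ccccc1)(c1ccccc1)OC[C@H]2OC(=O)[C@@H](CN(C)C)[C@@H]2[C@@H](OC(=O)CCl)C/C(COC(C)=O)=C\CCO[Si](C)(C)C(C)(C)C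
F0 | step 15 | none | none
F8 | step 19 | [(3R,3aS,4S,6E,10E,11aR)-4-[(tert-butyldimethylsilyl)oxy]-3-[(dimethylamino)methyl]-10-(hydroxymethyl)-2-oxo-2,3,3a,4,5,8,9,11a-octahydrocyclodeca[b]furan-6-yl]methyl acetate | CC(C)(C)[Si](C)(C)O[C@H]1C/C(COC(C)=O)=C\CC/C(CO)=C\[C@H]2OC(=O)[C@@H](CN(C)C)[C@H]12
A1 | alternative 1 | methyl (3R,4S,6E,10E)-4-[(tert-butyldimethylsilyl)oxy]-6-{[(tert-butyldimethylsilyl)oxy]methyl}-3-formyl-11-iodo-10-{[(4-methoxybenzyl)oxy]methyl}undeca-6,10-dienoate (open-chain aldehyde ester, iodine cis to C3) | O=C[C@H](CC(=O)OC)[C@@H](O[Si](C)(C)C(C)(C)C)C/C(CO[Si](C)(C)C(C)(C)C)=C\CC/C(COCc1ccc(OC)cc1)=C\I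
A2 | alternative 1 | trans-fused cyclodecadieno-γ-butyrolactone with C11 as CH2, O8 and O14 silylated, O15 as 4-methoxybenzyl ether | CC(C)(C)[Si](C)(C)O[C@H]1C/C(CO[Si](C)(C)C(C)(C)C)=C\CC/C(COCc3ccc(OC)cc3)=C\[C@H]2OC(=O)C[C@H]12
A3 | alternative 2 | trimethylsilyl enol ether (C6=C9) of the 4,10-disubstituted cycloocta-dienone, all ring double bonds cis | C1/C=C(CO[Si](C)(C)C(C)(C)C)\C=C(O[Si](C)(C)C)/C=C(COCc2ccc(OC)cc2)\C1
A4 | alternative 2 | methyl 4-oxobut-3-enoate (ketene from methyl succinyl chloride) | COC(=O)CC=C=O
A5 | alternative 2 | 2-substituted cyclodeca-4,8-diene-1,3-dione (C7 stereolabile) | COC(=O)CC1C(=O)C/C(CO[Si](C)(C)C(C)(C)C)=C\CC/C(COCc2ccc(OC)cc2)=C\C1=O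
A6 | alternative 3 | thirteen-membered allylic ether with tributylstannyl group at C8 and a 2,5-dihydrofuran spanning C6, C7, C11 and C12 | CCCC[Sn](CCCC)(CCCC)[C@@H]1OCC2=C[C@H](OC2)/C=C(COCc3ccc(OC)cc3)\CC/C=C(CO[Si](C)(C)C(C)(C)C)\C1
A7 | alternative 3 | cyclodecadienol fused to a 3-methylenetetrahydrofuran (free C8 hydroxyl) | O[C@H]1C/C(CO[Si](C)(C)C(C)(C)C)=C\CC/C(COCc3ccc(OC)cc3)=C\[C@H]2OCC(=C)[C@H]12
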